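## Plan

- **Cuts:** first the cinnamyl O–acyl bond. Then C2–H is traced back to C2–B. Then the C3–CH2 bond and the C2–aryl bond of the dihydrofuran ring are cut together. This restores an aromatic benzofuran and leaves three pieces: benzofuran 6, guaiacylboronic ester 10 and iodomethyl ester 15.
- **Enabling feature:** the O1–C2=C3 enol-ether edge of the benzofuran ring. With a tetracoordinate boron on C2, C3 becomes a carbon nucleophile and C2 the terminus of a 1,2-shift. The trans C2-aryl/C3-CH2O pattern of the target is what an anti addition across C2=C3 leaves.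
- **Forward order:** the furan ring is made first by aryloxyacetal cyclodehydration, and the C5 side chain is added by Suzuki coupling. The three-component dearomatising coupling follows. Next, C–B is converted to C–H with loss of all silyl groups, and last the second 4-hydroxybenzoate is attached.
- **Stereochemistry:** C3 comes from face selection by the C2-symmetric diol on boron, a helper that leaves together with boron. C2 is set relative to C3 by the antiperiplanar shift and by retentive protodeboronation. The E-alkene comes from the vinylboronate.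

Key step: step 9

Remark: the sense of induction by the diol in step 9 is not assigned in advance, and its two enantiomers are equally available.

## Route

Step 1
Reactants: 1 4-bromo-2-methoxyphenol; 2 bromoacetaldehyde diethyl acetal
Product: 3 4-bromo-1-(2,2-diethoxyethoxy)-2-methoxybenzene
Conditions: K2CO3, DMF, 120 °C
Reagents that add atoms: none
Why: Williamson ether synthesis of a phenoxide with a primary bromide, and the acetal is inert to base.

Step 2
Reactants: 3 4-bromo-1-(2,2-diethoxyethoxy)-2-methoxybenzene
Product: 4 5-bromo-7-methoxybenzofuran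
Conditions: PPA, PhCl, 130 °C
Reagents that add atoms: none
Why: Acid-promoted cyclodehydration of an aryloxyacetaldehyde acetal (intramolecular Friedel–Crafts attack of the oxocarbenium ion, then loss of ethanol) can only close onto the single free position ortho to the ether oxygen, which fixes the 5-bromo-7-methoxy pattern.

Step 3
Reactants: 4 5-bromo-7-methoxybenzofuran; 5 (E)-tert-butyldimethyl{[3-(4,4,5,5-tetramethyl-1,3,2-dioxaborolan-2-yl)allyl]oxy}silane
Product: 6 (E)-tert-butyl{[3-(7-methoxybenzofuran-5-yl)allyl]oxy}dimethylsilane
Conditions: Pd(dppf)Cl2 (cat.), K2CO3, dioxane/H2O, 85 °C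
Reagents that add atoms: none
Why: Suzuki–Miyaura coupling of an aryl bromide with an (E)-alkenylboronate proceeds with retention of alkene geometry, and the primary silyl ether tolerates aqueous carbonate.

Step 4
Reactants: 7 (4-hydroxy-3-methoxyphenyl)boronic acid; 8 threo-1,2-dicyclohexylethane-1,2-diol (of the appropriate hand for step 9)
Product: 9 4-(trans-4,5-dicyclohexyl-1,3,2-dioxaborolan-2-yl)-2-methoxyphenol
Conditions: PhMe, Dean–Stark, reflux
Reagents that add atoms: none
Why: Condensation of a boronic acid with a 1,2-diol to the five-membered boronic ester is driven by removal of water and does not touch the carbinol stereocentres.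

Step 5
Reactants: 9 4-(trans-4,5-dicyclohexyl-1,3,2-dioxaborolan-2-yl)-2-methoxyphenol
Product: 10 tert-butyl[4-(trans-4,5-dicyclohexyl-1,3,2-dioxaborolan-2-yl)-2-methoxyphenoxy]dimethylsilane
Conditions: TBSCl, imidazole, CH2Cl2, rt
Reagents that add atoms: tert-butyldimethylsilyl chloride, CC(C)(C)[Si](C)(C)Cl
Why: Standard imidazole-promoted O-silylation removes the acidic phenol proton that would quench the organolithium of step 9.

Step 6
Reactants: 11 4-hydroxybenzoic acid
Product: 13 4-(tert-butyldimethylsilyloxy)benzoic acid, via bis-silyl compound 12 (not isolated)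
Conditions: TBSCl (2.2 equiv), imidazole, DMF, rt; then AcOH/THF/H2O, rt
Reagents that add atoms: tert-butyldimethylsilyl chloride, CC(C)(C)[Si](C)(C)Cl
Why: Exhaustive silylation followed by mild aqueous acid relies on the much greater lability of a silyl ester than of an aryl silyl ether.

Step 7
Reactants: 13 4-(tert-butyldimethylsilyloxy)benzoic acid
Product: 14 chloromethyl 4-(tert-butyldimethylsilyloxy)benzoate
Conditions: ClCH2OSO2Cl, NaHCO3, n-Bu4NHSO4 (cat.), CH2Cl2/H2O, 0 °C to rt
Reagents that add atoms: chloromethyl chlorosulfate, ClCOS(=O)(=O)Cl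
Why: Phase-transfer O-alkylation of the carboxylate displaces chlorosulfate, the better leaving group, so the chloromethyl ester results, and bicarbonate is mild enough for the aryl silyl ether.

Step 8
Reactants: 14 chloromethyl 4-(tert-butyldimethylsilyloxy)benzoate
Product: 15 iodomethyl 4-(tert-butyldimethylsilyloxy)benzoate
Conditions: NaI, acetone, rt, dark
Reagents that add atoms: sodium iodide, [Na+].[I-]
Why: The Finkelstein reaction is driven by precipitation of sodium chloride and gives the far more SN2-active α-acyloxy iodide.

Step 9
Reactants: 6 (E)-tert-butyl{[3-(7-methoxybenzofuran-5-yl)allyl]oxy}dimethylsilane; 10 tert-butyl[4-(trans-4,5-dicyclohexyl-1,3,2-dioxaborolan-2-yl)-2-methoxyphenoxy]dimethylsilane; 15 iodomethyl 4-(tert-butyldimethylsilyloxy)benzoate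
Product: 18 {(2S,3R)-2-[4-(tert-butyldimethylsilyloxy)-3-methoxyphenyl]-2-(trans-4,5-dicyclohexyl-1,3,2-dioxaborolan-2-yl)-7-methoxy-5-[(E)-3-(tert-butyldimethylsilyloxy)prop-1-enyl]-2,3-dihydrobenzofuran-3-yl}methyl 4-(tert-butyldimethylsilyloxy)benzoate, via 2-lithiobenzofuran 16 (not isolated), via lithium boronate 17 (not isolated)
Conditions: LDA, THF, −78 °C; 10, −78 to 0 °C; 15, −78 to −20 °C, dark
Reagents that add atoms: none
Why: Proposed new method: C2-lithiation of 6 and addition to 10 give boronate 17, whose O1–C2=C3 enol-ether π bond, raised in energy by the adjacent C–B(ate) σ bond, attacks the CH2–I carbon of 15 through C3 (SN2) while the guaiacyl group shifts from boron to C2 antiperiplanar to the incoming carbon, so the C3–CH2 and C2–aryl bonds form in one dearomatising event that joins three components and closes no ring. The closest known reaction types are the alkyl-halide- and allyl-induced dearomatising 1,2-boronate shifts of indol-2-yl boronates and the halogen-induced shift of benzofuran-2-yl boronates; new here are the pairing of a benzofuranyl boronate with an acyloxymethyl iodide and face control by a diol on boron. The relative configuration (aryl trans to CH2O, boron cis to it) follows from the anti stereospecificity of the shift. The absolute configuration at C3 is controlled by the diol, used as the enantiomer that delivers (2S,3R)-18: in the reactive conformer the migrating aryl stands perpendicular to the ring plane and the dioxaborolane lies on the face the electrophile must use, where only one of the two diastereomeric arrangements turns the cyclohexyl group on the C3 side away from the trajectory and places the other one under O1, the same kind of differentiation this diol exerts in the Matteson homologation. Site selectivity for C3 over the guaiacyl ring or the ester carbonyl rests on the much higher nucleophilicity of the heteroaryl β-carbon, the blocked para position of the guaiacyl ligand, the activated α-acyloxy iodide and the donor-deactivated benzoate, and LDA instead of an alkyllithium spares the styrenyl alkene. The two possible boronates are diastereomers, so the minor one should be removable by chromatography or crystallisation before boron is taken out.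

Step 10
Reactants: 18 the (2S,3R)-boronic ester of step 9
Product: 19 {(2S,3R)-2-(4-hydroxy-3-methoxyphenyl)-5-[(E)-3-hydroxyprop-1-enyl]-7-methoxy-2,3-dihydrobenzofuran-3-yl}methyl 4-hydroxybenzoate
Conditions: TBAF·3H2O (excess), THF/PhMe, rt
Reagents that add atoms: none
Why: Fluoride-mediated protodeboronation of a tertiary benzylic boronic ester is a stereoretentive reaction type in which water hydrogen-bonded to the fluoroboronate delivers the proton to the face that boron leaves, so H should end up cis to the C3 side chain and the aryl group stays trans, while the same reagent cleaves the three silyl ethers and the donor-deactivated benzoate survives.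

Step 11
Reactants: 19 the triol monoester of step 10; 11 4-hydroxybenzoic acid
Product: 20 quiquesetinerviusin A
Conditions: PPh3, DIAD, THF, 0 °C to rt
Reagents that add atoms: none
Why: Mitsunobu esterification should be chemoselective because only the aliphatic allylic hydroxyl is activated as the oxyphosphonium and only the carboxylic acid, several pKa units more acidic than the phenols, acts as the nucleophile (a selectivity known for phenolic acids), and direct SN2 attack keeps the conjugated E-alkene and touches no stereocentre.

## Compound list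

1 | 4-bromo-2-methoxyphenol | COc1cc(Br)ccc1O | starting material
2 | bromoacetaldehyde diethyl acetal | CCOC(CBr)OCC | starting material
3 | 4-bromo-1-(2,2-diethoxyethoxy)-2-methoxybenzene | CCOC(COc1ccc(Br)cc1OC)OCC | intermediate
4 | 5-bromo-7-methoxybenzofuran | COc1cc(Br)cc2ccoc12 | intermediate
5 | (E)-tert-butyldimethyl{[3-(4,4,5,5-tetramethyl-1,3,2-dioxaborolan-2-yl)allyl]oxy}silane | CC(C)(C)[Si](C)(C)OC/C=C/B1OC(C)(C)C(C)(C)O1 | starting material
6 | (E)-tert-butyl{[3-(7-methoxybenzofuran-5-yl)allyl]oxy}dimethylsilane | COc1cc(/C=C/CO[Si](C)(C)C(C)(C)C)cc2ccoc12 | intermediate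
7 | (4-hydroxy-3-methoxyphenyl)boronic acid | COc1cc(B(O)O)ccc1O | starting material
8 | threo-1,2-dicyclohexylethane-1,2-diol (one enantiomer; diol configuration not encoded in the SMILES of 8 or of its boronates) | OC(C1CCCCC1)C(O)C1CCCCC1 | starting material
9 | 4-(trans-4,5-dicyclohexyl-1,3,2-dioxaborolan-2-yl)-2-methoxyphenol | COc1cc(B2OC(C3CCCCC3)C(C3CCCCC3)O2)ccc1O | intermediate
10 | tert-butyl[4-(trans-4,5-dicyclohexyl-1,3,2-dioxaborolan-2-yl)-2-methoxyphenoxy]dimethylsilane | COc1cc(B2OC(C3CCCCC3)C(C3CCCCC3)O2)ccc1O[Si](C)(C)C(C)(C)C | intermediate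
11 | 4-hydroxybenzoic acid | OC(=O)c1ccc(O)cc1 | starting material
12 | tert-butyldimethylsilyl 4-(tert-butyldimethylsilyloxy)benzoate | CC(C)(C)[Si](C)(C)OC(=O)c1ccc(O[Si](C)(C)C(C)(C)C)cc1 | intermediate
13 | 4-(tert-butyldimethylsilyloxy)benzoic acid | CC(C)(C)[Si](C)(C)Oc1ccc(cc1)C(=O)O | intermediate
14 | chloromethyl 4-(tert-butyldimethylsilyloxy)benzoate | CC(C)(C)[Si](C)(C)Oc1ccc(cc1)C(=O)OCCl | intermediate
15 | iodomethyl 4-(tert-butyldimethylsilyloxy)benzoate | CC(C)(C)[Si](C)(C)Oc1ccc(cc1)C(=O)OCI | intermediate
16 | 2-lithio derivative of 6 | [Li]c1cc2cc(/C=C/CO[Si](C)(C)C(C)(C)C)cc(OC)c2o1 | intermediate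
17 | lithium (benzofuran-2-yl)(guaiacyl)boronate of diol 8 | [Li+].COc1cc([B-]2(c3cc4cc(/C=C/CO[Si](C)(C)C(C)(C)C)cc(OC)c4o3)OC(C3CCCCC3)C(C3CCCCC3)O2)ccc1O[Si](C)(C)C(C)(C)C | intermediate
18 | (2S,3R)-2-aryl-2-boryl-3-(acyloxymethyl)-2,3-dihydrobenzofuran, fully silylated (aryl trans and boron cis to the C3 side chain) | COc1cc([C@@]2(B4OC(C5CCCCC5)C(C5CCCCC5)O4)Oc3c(OC)cc(/C=C/CO[Si](C)(C)C(C)(C)C)cc3[C@@H]2COC(=O)c2ccc(O[Si](C)(C)C(C)(C)C)cc2)ccc1O[Si](C)(C)C(C)(C)C | intermediate
19 | {(2S,3R)-2-(4-hydroxy-3-methoxyphenyl)-5-[(E)-3-hydroxyprop-1-enyl]-7-methoxy-2,3-dihydrobenzofuran-3-yl}methyl 4-hydroxybenzoate | COc1cc([C@H]2Oc3c(OC)cc(/C=C/CO)cc3[C@@H]2COC(=O)c2ccc(O)cc2)ccc1O | intermediate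
20 | quiquesetinerviusin A, (2S,3R) | COc1cc([C@H]2Oc3c(OC)cc(/C=C/COC(=O)c4ccc(O)cc4)cc3[C@@H]2COC(=O)c2ccc(O)cc2)ccc1O | target

## Step count

Total step count: 11.

Longest linear sequence: 6 (steps 1, 2, 3, 9, 10, 11, or equally steps 6, 7, 8, 9, 10, 11).

## Steps most likely to fail

**First, step 9 (labelled).** Face discrimination by the diol may be insufficient. Alkylation of the boronate may also be so slow that proton capture or attack at the ester carbonyl competes. The fallback uses known chemistry, sets out from 11 and comes back at 20. Commercial (E)-coniferyl alcohol is esterified with 11 under Mitsunobu conditions to give (E)-coniferyl 4-hydroxybenzoate F1. One-electron oxidation (Ag2O in CH2Cl2/acetone, or peroxidase/H2O2) brings about the β-5 phenoxy-radical coupling and closure of the resulting quinone methide to the trans-dihydrobenzofuran. The less oxidisable 4-hydroxybenzoate phenols remain spectators. The dimer forms as a racemate, that is 20 together with its (2R,3S)-enantiomer F2. Preparative chromatography on a chiral stationary phase returns 20.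

**Second, step 10.** C–B cleavage may slow down once the phenoxides are set free. Retention may also be lost if a free benzylic carbanion is protonated from the open face, which would invert C2. The fallback replaces kinetic retention by thermodynamic correction at a stage without the acid-sensitive cinnamyl alcohol. It sets out from 4 and comes back at 19.
- Bromide 4 is lithiated with LDA and combined with 10 and 15 as in step 9, giving the 5-bromo boronic ester F3.
- Fluoride treatment gives the bromo diphenol, which may contain the cis (2R,3R) bromide F4.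
- Catalytic TFA in CH2Cl2 equilibrates C2 through the 4-hydroxybenzyl cation (quinone methide) to the more stable trans (2S,3R) bromide F5, while C3 is untouched.
- Stille coupling of F5 with (E)-3-(tributylstannyl)prop-2-en-1-ol gives 19.

**Third, step 11.** O-alkylation of a phenol or allylic transposition may compete during the Mitsunobu reaction. The fallback keeps all phenols masked during acylation, sets out from 18 and comes back at 20. Mild acid (PPTS, MeOH/CH2Cl2) removes only the aliphatic silyl ether to give the allylic alcohol F6. Carbodiimide coupling (EDC, DMAP) with acid 13 gives the fully protected diester boronate F7. TBAF·3H2O then effects protodeboronation and removal of the three aryl silyl ethers in the last operation to give 20.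

## Further compounds

F1 | step 9 | (E)-coniferyl 4-hydroxybenzoate | COc1cc(/C=C/COC(=O)c2ccc(O)cc2)ccc1O
F2 | step 9 | (2R,3S)-enantiomer of 20 | COc1cc([C@@H]2Oc3c(OC)cc(/C=C/COC(=O)c4ccc(O)cc4)cc3[C@H]2COC(=O)c2ccc(O)cc2)ccc1O
F3 | step 10 | 5-bromo analogue of 18, (2S,3R) | COc1cc([C@@]2(B4OC(C5CCCCC5)C(C5CCCCC5)O4)Oc3c(OC)cc(Br)cc3[C@@H]2COC(=O)c2ccc(O[Si](C)(C)C(C)(C)C)cc2)ccc1O[Si](C)(C)C(C)(C)C
F4 | step 10 | [(2R,3R)-5-bromo-2-(4-hydroxy-3-methoxyphenyl)-7-methoxy-2,3-dihydrobenzofuran-3-yl]methyl 4-hydroxybenzoate (cis) | COc1cc([C@@H]2Oc3c(OC)cc(Br)cc3[C@@H]2COC(=O)c2ccc(O)cc2)ccc1O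
F5 | step 10 | [(2S,3R)-5-bromo-2-(4-hydroxy-3-methoxyphenyl)-7-methoxy-2,3-dihydrobenzofuran-3-yl]methyl 4-hydroxybenzoate (trans) | COc1cc([C@H]2Oc3c(OC)cc(Br)cc3[C@@H]2COC(=O)c2ccc(O)cc2)ccc1O
F6 | step 11 | allylic alcohol from 18 with aryl silyl ethers and boronic ester retained | COc1cc([C@@]2(B4OC(C5CCCCC5)C(C5CCCCC5)O4)Oc3c(OC)cc(/C=C/CO)cc3[C@@H]2COC(=O)c2ccc(O[Si](C)(C)C(C)(C)C)cc2)ccc1O[Si](C)(C)C(C)(C)C
F7 | step 11 | fully protected diester boronate | COc1cc([C@@]2(B4OC(C5CCCCC5)C(C5CCCCC5)O4)Oc3c(OC)cc(/C=C/COC(=O)c4ccc(O[Si](C)(C)C(C)(C)C)cc4)cc3[C@@H]2COC(=O)c2ccc(O[Si](C)(C)C(C)(C)C)cc2)ccc1O[Si](C)(C)C(C)(C)C
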